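Target 21 ⇐ Pd-catalysed hydroxycarbonylation of the Δ7 enol triflate 19 ⇐ kinetic triflation of decalone 18 (C8=O, C9 side chain in place).
Ring B of 18 (C5–C6–C7–C8–C9–C10) ⇐ one-carbon enlargement of the cyclopentanone ring (C5–C6–C8–C9–C10) of trans-hydrindan-2-one 15; Me3SiCHN2 supplies C7, which enters between C6 and C8.
Enabling feature: the C8 carbonyl of the five-membered ring sits between a free CH2 (C6) and a tertiary CH (C9) backed by quaternary C10, so only C6 migrates; the carbonyl stays next to C9 and later marks C8 for the carboxyl group and C7 for the alkene.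
15 ⇐ hydrogenation (sets C5 and C9) of dienone 14 ⇐ aldol condensation of bicyclic enone 6 (C9–H2 is its only enolisable site) with aldehyde 11 (C13 from (R)-2-methylbutane-1,4-diol).
6 ⇐ Wacker oxidation and aldol ring closure ⇐ allyl ketone 4 ⇐ Pd-catalysed decarboxylative asymmetric allylation (sets C10). Ring order: ring A (present in ketone 1), five-membered ring (step 4), ring B by enlargement of that ring (step 10).

Key step: step 10

Remark: atoms carry labdane numbering (ring A = C1–C5, C10; ring B = C5–C10; side chain C11–C14; the C10 methyl defines the β-face); the (R)-configured phosphinooxazoline ligand is assumed to give (R)-4, since the (S)-ligand gives (S)-configured α-quaternary ketones in this reaction class, and crystallisation of the semicarbazone of 6 is available if the enantiomeric purity needs upgrading.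

Step 1
Reactants: 1 2,2,6-trimethylcyclohexan-1-one (racemic), 2 allyl chloroformate
Product: 3 allyl 2,6,6-trimethylcyclohex-1-en-1-yl carbonate
Conditions: LiN(SiMe3)2, THF, 0 °C; then 2, −78 °C to 23 °C
Reagents that add atoms: allyl chloroformate, C=CCOC(=O)Cl
Why: 1 can be deprotonated only at its single α-CH (the other α-carbon is quaternary), and the hindered tetrasubstituted lithium enolate should be acylated on oxygen by the chloroformate (enolate O-acylation), which erases the stereocentre of racemic 1.

Step 2
Reactants: 3 allyl enol carbonate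
Product: 4 (2R)-2,6,6-trimethyl-2-(prop-2-en-1-yl)cyclohexan-1-one
Conditions: Pd2(dba)3 (2.5 mol %), (R)-t-BuPHOX [(4R)-4-tert-butyl-2-(2-diphenylphosphanylphenyl)-4,5-dihydrooxazole] (6 mol %), THF, 25 °C
Reagents that add atoms: none
Why: Decarboxylative asymmetric allylic alkylation (Tsuji-type): zerovalent palladium ionises the allyl carbonate, CO2 is lost, and the chiral ligand on the π-allylpalladium enolate decides which enolate face is allylated, which should set the quaternary centre (future C10) as R.

Step 3
Reactants: 4 allyl ketone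
Product: 5 (2R)-2,6,6-trimethyl-2-(2-oxopropyl)cyclohexan-1-one
Conditions: PdCl2 (cat.), Cu(OAc)2·H2O (cat.), O2 (1 atm), DMA/H2O 7:1, 23 °C
Reagents that add atoms: water, O
Why: Wacker oxidation: hydroxypalladation of the terminal alkene at its internal carbon should give the methyl ketone without touching the quaternary centre.

Step 4
Reactants: 5 1,4-diketone
Product: 6 (7aR)-4,4,7a-trimethyl-1,4,5,6,7,7a-hexahydro-2H-inden-2-one
Conditions: KOH, xylenes, 110 °C, azeotropic removal of water
Reagents that add atoms: none
Why: Intramolecular aldol condensation: the ring carbonyl has no α-hydrogen (two quaternary neighbours), so only the methyl ketone enolises and its CH3 carbon (future C6) closes the five-membered ring onto C5 (5-(enolexo)-exo-trig), dehydration giving the C5=C6 enone.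

Step 5
Reactants: 7 (2R)-2-methylbutane-1,4-diol
Product: 8 (3R)-3-methyloxolane
Conditions: TsOH·H2O (cat.), neat, 140 °C, product distilled out
Reagents that add atoms: none
Why: Acid-catalysed cyclodehydration of a 1,4-diol (intramolecular SN2 at a primary carbinol carbon, 5-exo-tet) should give the oxolane without involving the stereocentre.

Step 6
Reactants: 8 (3R)-3-methyloxolane, 9 2-methylpropanoyl chloride
Product: 10 (2R)-4-iodo-2-methylbutyl 2-methylpropanoate
Conditions: NaI, MeCN, 0 °C to 23 °C
Reagents that add atoms: 2-methylpropanoyl chloride, CC(C)C(Cl)=O; sodium iodide, [Na+].[I-]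
Why: Acylative ether cleavage: the acyl iodide formed in the flask acylates the ring oxygen and iodide should open the oxonium ion by SN2 at the α-carbon whose neighbour is unbranched, which leaves the ester on the CH2 next to the stereocentre (C14) and the iodide on C11.

Step 7
Reactants: 10 iodo ester
Product: 11 (2R)-2-methyl-4-oxobutyl 2-methylpropanoate
Conditions: Me3NO (anhydrous), DMSO, 23 °C
Reagents that add atoms: trimethylamine N-oxide, C[N+](C)(C)[O-]
Why: Kornblum-type oxidation: the primary iodide O-alkylates the amine oxide and the alkoxyammonium salt collapses to the aldehyde, which should leave the ester and the β-stereocentre (C13) untouched.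

Step 8
Reactants: 6 bicyclic enone, 11 side-chain aldehyde
Product: 14 (7aS)-4,4,7a-trimethyl-1-[(3R)-3-methyl-4-(2-methylpropanoyloxy)butylidene]-1,4,5,6,7,7a-hexahydro-2H-inden-2-one (E/Z mixture), via lithium aldolate 12 (not isolated), via aldol mesylate 13 (not isolated)
Conditions: LiN(iPr)2, THF, −78 °C, then 11; MsCl, −78 °C to 0 °C; DBU, 0 °C to 23 °C
Reagents that add atoms: none
Why: Aldol condensation: C9–H2 is the only enolisable position of 6 (both γ-carbons are quaternary), so the cross-conjugated lithium enolate should add to 11 through C9 and the mesylated aldolate eliminate by E1cB to the C9=C11 alkylidene, whose geometry and transient stereocentres are inconsequential.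

Step 9
Reactants: 14 cross-conjugated dienone
Product: 15 (1R,3aS,7aS)-4,4,7a-trimethyl-1-[(3R)-3-methyl-4-(2-methylpropanoyloxy)butyl]octahydro-2H-inden-2-one
Conditions: H2 (4 atm), Pd/C, EtOAc, 23 °C
Reagents that add atoms: none
Why: Heterogeneous catalytic hydrogenation: both C=C bonds should take up hydrogen from the α-face, because the β-face of C9 is shielded by the C10 methyl group and that of C5 by the syn-axial C10 and C4 methyl groups, which sets C9 (R, side chain β) and C5 (S, trans ring fusion).

Step 10
Reactants: 15 trans-hydrindan-2-one, 16 (diazomethyl)trimethylsilane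
Product: 18 (1R,4aS,8aS)-5,5,8a-trimethyl-1-[(3R)-3-methyl-4-(2-methylpropanoyloxy)butyl]octahydronaphthalen-2(1H)-one, via α-silyl ketone 17 (not isolated)
Conditions: BF3·OEt2, CH2Cl2, −78 °C to −30 °C; then 1 M HCl, THF, 23 °C
Reagents that add atoms: (diazomethyl)trimethylsilane, C[Si](C)(C)C=[N+]=[N-]
Why: BF3 activates the C8 carbonyl, the diazo carbon of 16 adds to it, and in the β-oxido diazonium ion the C6–C8 bond anti to the leaving N2 shifts to the new carbon (C7) with loss of nitrogen, after which the α-silyl ketone 17 is protodesilylated on acidic work-up. The closest known reaction type is the Lewis-acid-promoted ring homologation of cycloalkanones with trimethylsilyldiazomethane (a Tiffeneau–Demjanov-type diazoalkane insertion). No ring is closed by cyclisation: the five-membered ring C5–C6–C8–C9–C10 is enlarged to six-membered ring B by a 1,2-alkyl shift that inserts C7 between C6 and C8, helped by relief of the strain of the trans-fused cyclopentanone. The only new stereocentre is the silicon-bearing C7 of 17, which is erased on desilylation, while C5, C9 and C10 are spectators (C9 stays α to the carbonyl but should not enolise at −78 °C). The step needs migration of C6 and not of C9, and a single insertion: C9 is tertiary and backed by quaternary C10, so the bulky silyl-substituted diazo carbon should align anti to the unhindered C6 methylene, and the hindered α-silyl ketone 17 should not react a second time. The surviving C8 carbonyl is the handle that later delivers the C7=C8 double bond and the carboxyl carbon.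

Step 11
Reactants: 18 decalone
Product: 19 (1R,4aS,8aS)-5,5,8a-trimethyl-1-[(3R)-3-methyl-4-(2-methylpropanoyloxy)butyl]-1,4,4a,5,6,7,8,8a-octahydronaphthalen-2-yl trifluoromethanesulfonate
Conditions: KN(SiMe3)2, THF, −78 °C; then PhNTf2, −78 °C to 0 °C
Reagents that add atoms: N-phenylbis(trifluoromethanesulfonimide), O=S(=O)(N(c1ccccc1)S(=O)(=O)C(F)(F)F)C(F)(F)F
Why: Kinetic enolate triflation: the bulky amide base should remove a proton from the unhindered C7 methylene and not from the tertiary C9–H next to quaternary C10 or from the ester, and O-sulfonylation of the potassium enolate fixes the double bond at C7=C8 without touching C9.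

Step 12
Reactants: 19 enol triflate, 20 carbon monoxide
Product: 21 (1R,4aS,8aS)-5,5,8a-trimethyl-1-[(3R)-3-methyl-4-(2-methylpropanoyloxy)butyl]-1,4,4a,5,6,7,8,8a-octahydronaphthalene-2-carboxylic acid (target)
Conditions: Pd(OAc)2 (cat.), PPh3 (cat.), KOAc, CO (1 atm), DMF/H2O, 60 °C; then dilute aqueous HCl
Reagents that add atoms: carbon monoxide, [C-]#[O+]; water, O
Why: Pd-catalysed hydroxycarbonylation of an enol triflate: oxidative addition of zerovalent palladium into the C8–O bond, CO insertion and hydrolysis of the acylpalladium species should give the α,β-unsaturated acid under conditions that leave the isobutyrate and all stereocentres intact.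

Compound list
1 | 2,2,6-trimethylcyclohexan-1-one (racemic) | CC1CCCC(C)(C)C1=O | starting material
2 | allyl chloroformate | C=CCOC(=O)Cl | starting material
3 | allyl 2,6,6-trimethylcyclohex-1-en-1-yl carbonate | C=CCOC(=O)OC1=C(C)CCCC1(C)C | intermediate
4 | (2R)-2,6,6-trimethyl-2-(prop-2-en-1-yl)cyclohexan-1-one | C=CC[C@@]1(C)CCCC(C)(C)C1=O | intermediate
5 | (2R)-2,6,6-trimethyl-2-(2-oxopropyl)cyclohexan-1-one | CC(=O)C[C@@]1(C)CCCC(C)(C)C1=O | intermediate
6 | (7aR)-4,4,7a-trimethyl-1,4,5,6,7,7a-hexahydro-2H-inden-2-one | O=C1C[C@@]2(C)CCCC(C)(C)C2=C1 | intermediate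
7 | (2R)-2-methylbutane-1,4-diol | OC[C@H](C)CCO | starting material
8 | (3R)-3-methyloxolane | C[C@@H]1CCOC1 | intermediate
9 | 2-methylpropanoyl chloride | CC(C)C(Cl)=O | starting material
10 | (2R)-4-iodo-2-methylbutyl 2-methylpropanoate | CC(C)C(=O)OC[C@H](C)CCI | intermediate
11 | (2R)-2-methyl-4-oxobutyl 2-methylpropanoate | CC(C)C(=O)OC[C@H](C)CC=O | intermediate
12 | lithium aldolate from 6 and 11 (new C9–C11 bond; C9 and C11 as mixtures) | O=C1C(C([O-])C[C@@H](C)COC(=O)C(C)C)[C@@]2(C)CCCC(C)(C)C2=C1.[Li+] | intermediate
13 | methanesulfonate of the aldol adduct (C11–OMs; C9 and C11 as mixtures) | O=C1C(C(OS(C)(=O)=O)C[C@@H](C)COC(=O)C(C)C)[C@@]2(C)CCCC(C)(C)C2=C1 | intermediate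
14 | (7aS)-4,4,7a-trimethyl-1-[(3R)-3-methyl-4-(2-methylpropanoyloxy)butylidene]-1,4,5,6,7,7a-hexahydro-2H-inden-2-one (E/Z mixture) | O=C1C(=CC[C@@H](C)COC(=O)C(C)C)[C@@]2(C)CCCC(C)(C)C2=C1 | intermediate
15 | (1R,3aS,7aS)-4,4,7a-trimethyl-1-[(3R)-3-methyl-4-(2-methylpropanoyloxy)butyl]octahydro-2H-inden-2-one | CC(C)C(=O)OC[C@H](C)CC[C@H]1C(=O)C[C@H]2C(C)(C)CCC[C@]12C | intermediate
16 | (diazomethyl)trimethylsilane | C[Si](C)(C)C=[N+]=[N-] | starting material
17 | (1R,4aS,8aS)-5,5,8a-trimethyl-1-[(3R)-3-methyl-4-(2-methylpropanoyloxy)butyl]-3-(trimethylsilyl)octahydronaphthalen-2(1H)-one (C3 epimers) | CC(C)C(=O)OC[C@H](C)CC[C@H]1C(=O)C([Si](C)(C)C)C[C@H]2C(C)(C)CCC[C@]12C | intermediate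
18 | (1R,4aS,8aS)-5,5,8a-trimethyl-1-[(3R)-3-methyl-4-(2-methylpropanoyloxy)butyl]octahydronaphthalen-2(1H)-one | CC(C)C(=O)OC[C@H](C)CC[C@H]1C(=O)CC[C@H]2C(C)(C)CCC[C@]12C | intermediate
19 | (1R,4aS,8aS)-5,5,8a-trimethyl-1-[(3R)-3-methyl-4-(2-methylpropanoyloxy)butyl]-1,4,4a,5,6,7,8,8a-octahydronaphthalen-2-yl trifluoromethanesulfonate | CC(C)C(=O)OC[C@H](C)CC[C@H]1C(OS(=O)(=O)C(F)(F)F)=CC[C@H]2C(C)(C)CCC[C@]12C | intermediate
20 | carbon monoxide | [C-]#[O+] | starting material
21 | (1R,4aS,8aS)-5,5,8a-trimethyl-1-[(3R)-3-methyl-4-(2-methylpropanoyloxy)butyl]-1,4,4a,5,6,7,8,8a-octahydronaphthalene-2-carboxylic acid | CC(C)C(=O)OC[C@H](C)CC[C@H]1C(C(=O)O)=CC[C@H]2C(C)(C)CCC[C@]12C | target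

Total step count: 12. Longest linear sequence: 9 steps (steps 1–4 and 8–12, from ketone 1); the side-chain branch (steps 5–7) joins at step 8.

Steps most likely to fail

1. Step 10 (key ring expansion). What may go wrong: competing migration of C9 to give the regioisomeric ketone, a second insertion, or Lewis-acid-induced epimerisation next to the carbonyl. The fallback sets out from 15 and comes back at 18. Kinetic enolisation of 15 at C6 and silylation (LiN(iPr)2, Me3SiCl, THF, −78 °C) should give the trimethylsilyl enol ether F1. Cyclopropanation of its C6=C8 double bond (Et2Zn, CH2I2, CH2Cl2, 0 °C; Simmons–Smith reaction) gives the siloxycyclopropane F2, in which the future C7 bridges C6 and C8. Oxidative opening with FeCl3 in DMF cleaves the ring-fusion bond C6–C8 (alkoxy radical β-scission to the secondary C6 radical, chlorine transfer) to the ring-enlarged β-chloro ketone F3. Elimination (NaOAc, MeOH, reflux) gives the Δ6-enone F4, and hydrogenation (H2, Pd/C, EtOAc) returns decalone 18. Here the regiochemistry is fixed by the position of the enol ether and no longer by migratory aptitude.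

2. Step 9 (double hydrogenation). What may go wrong: poor facial selectivity at C5 or C9 on the metal surface, migration of the exocyclic alkene along the side chain before it is reduced, or incomplete reduction of the hindered ring alkene. The fallback sets out from 14 and comes back at 15, and separates the two events. Conjugate hydride addition to the exocyclic enone (LiBH(s-Bu)3, THF, −78 °C) and kinetic protonation of the resulting enolate at C9 from the open α-face (AcOH, −78 °C) should give the ring enone F5 with the 9β side chain. The hindered C5=C6 bond is then reduced by metal-hydride hydrogen atom transfer (Mn(dpm)3, tris(dipivaloylmethanato)manganese, trivalent manganese, cat.; PhSiH3, i-PrOH, 23 °C), in which the bulky hydride donor should reach C5 only from the α-face, to give 15.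

3. Step 6 (acylative opening of the oxolane). What may go wrong: iodide attack at the other oxonium carbon, which would exchange the ester and iodide ends and give a constitutional isomer that is hard to separate. The fallback sets out from 7 (with 9) and comes back at 11, replacing steps 5–7. Silylation of the less hindered hydroxyl of 7 (t-BuPh2SiCl, imidazole, CH2Cl2, −20 °C; regioisomers separable at this stage) gives the mono-silyl ether F6. Acylation with 9 (pyridine, CH2Cl2) gives the silyl ether ester F7, desilylation (HF·pyridine, THF) gives the hydroxy ester F8, and Dess–Martin oxidation (DMP, CH2Cl2) gives aldehyde 11.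

Further compounds
F1 | step 10 | C6=C8 trimethylsilyl enol ether of 15: (1R,3aS,7aS)-4,4,7a-trimethyl-1-[(3R)-3-methyl-4-(2-methylpropanoyloxy)butyl]-2-(trimethylsilyloxy)-3a,4,5,6,7,7a-hexahydro-1H-indene | CC(C)C(=O)OC[C@H](C)CC[C@H]1C(O[Si](C)(C)C)=C[C@H]2C(C)(C)CCC[C@]12C
F2 | step 10 | siloxycyclopropane: CH2 (future C7) bridging C6 and C8 of F1, OSiMe3 on C8 | CC(C)C(=O)OC[C@H](C)CC[C@H]1C3(O[Si](C)(C)C)CC3[C@H]2C(C)(C)CCC[C@]12C
F3 | step 10 | β-chloro ketone: 18 bearing chlorine at C6 (naphthalenone position 4) | CC(C)C(=O)OC[C@H](C)CC[C@H]1C(=O)CC(Cl)[C@H]2C(C)(C)CCC[C@]12C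
F4 | step 10 | Δ6-enone: (1R,4aS,8aS)-5,5,8a-trimethyl-1-[(3R)-3-methyl-4-(2-methylpropanoyloxy)butyl]-4a,5,6,7,8,8a-hexahydronaphthalen-2(1H)-one | CC(C)C(=O)OC[C@H](C)CC[C@H]1C(=O)C=C[C@H]2C(C)(C)CCC[C@]12C
F5 | step 9 | ring enone with saturated 9β side chain: (1R,7aR)-4,4,7a-trimethyl-1-[(3R)-3-methyl-4-(2-methylpropanoyloxy)butyl]-1,4,5,6,7,7a-hexahydro-2H-inden-2-one | CC(C)C(=O)OC[C@H](C)CC[C@H]1C(=O)C=C2C(C)(C)CCC[C@]12C
F6 | step 6 | (2R)-4-[tert-butyl(diphenyl)silyl]oxy-2-methylbutan-1-ol | OC[C@H](C)CCO[Si](c1ccccc1)(c1ccccc1)C(C)(C)C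
F7 | step 6 | (2R)-4-[tert-butyl(diphenyl)silyl]oxy-2-methylbutyl 2-methylpropanoate | CC(C)C(=O)OC[C@H](C)CCO[Si](c1ccccc1)(c1ccccc1)C(C)(C)C
F8 | step 6 | (2R)-4-hydroxy-2-methylbutyl 2-methylpropanoate | CC(C)C(=O)OC[C@H](C)CCO
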